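The bond everything rests on is the one between C3 of ring A (the quinone carbon between C2–OH and C4=O) and the first CH2 of the tether. Both rings are fully substituted 1,4-benzoquinones joined only through the ends of a (CH2)14 chain, so each ring–chain bond maps onto a carboxyl terminus of hexadecanedioic acid. The key step makes the ring A bond by silver-catalysed decarboxylation: the primary radical from an acid that already carries ring B adds to the single ring C–H of intact 2-hydroxy-5-methoxy-6-methyl-1,4-benzoquinone, so the unprotected bis-quinone appears in one operation. The precursors are acid 13 and acceptor 19, each a free hydroxyquinone.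

Key step: step 11

Remark on the chemistry: acceptor 19 is not made by partial hydrolysis of quinone 4, because its two methoxy groups differ only kinetically and strong acid is expected, from the behaviour of 2,5-dimethoxy-3-alkylquinones, to cleave the methyl-flanked one first. Its substitution pattern is instead fixed by the mirror symmetry of resorcinol 18.

Step 1
Reactants: 1 1,2,4,5-tetramethoxybenzene
Product: 3 2,3,5,6-tetramethoxytoluene, via 2,3,5,6-tetramethoxyphenyllithium 2 (not isolated)
Conditions: n-BuLi (1.1 equiv), THF, 0 °C to rt; then CH3I, 0 °C to rt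
Reagents that add atoms: iodomethane, CI
Why: Directed ortho-lithiation followed by SN2 methylation: the ring C–H of 1 lies between two methoxy groups, is the most acidic site for n-BuLi, and the aryllithium 2 is trapped by iodomethane, one equivalent of base leaving the second, equivalent C–H untouched.

Step 2
Reactants: 3 2,3,5,6-tetramethoxytoluene
Product: 4 2,5-dimethoxy-3-methyl-1,4-benzoquinone
Conditions: (NH4)2Ce(NO3)6 (2.5 equiv), MeCN/H2O, 0 °C
Reagents that add atoms: water, O
Why: Oxidative demethylation of a para-dimethoxyarene by the tetravalent cerium salt (carbonyl oxygens from water); the two para pairs of methoxy groups in 3 are mirror images of each other, so only one para-quinone can result.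

Step 3
Reactants: 4 2,5-dimethoxy-3-methyl-1,4-benzoquinone
Product: 6 2,5-dihydroxy-3-methyl-1,4-benzoquinone, via disodium 2-methyl-3,6-dioxocyclohexa-1,4-diene-1,4-diolate 5 (not isolated)
Conditions: 2 M NaOH (excess), EtOH, rt to 50 °C, argon; then 2 M HCl
Reagents that add atoms: sodium hydroxide, [Na+].[OH-]
Why: Addition–elimination of hydroxide at both vinylogous-ester carbons (alkaline hydrolysis of a methoxyquinone) is run to completion, so no choice between the two methoxy groups arises, and the base-stable dianion 5 is simply protonated.

Step 4
Reactants: 7 hexadecanedioic acid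
Product: 8 dimethyl hexadecanedioate
Conditions: MeOH, H2SO4 (cat.), reflux
Reagents that add atoms: methanol, CO
Why: Fischer esterification of both carboxyl groups, driven by methanol as solvent.

Step 5
Reactants: 8 dimethyl hexadecanedioate
Product: 10 16-methoxy-16-oxohexadecanoic acid (hexadecanedioic acid monomethyl ester), via barium bis(16-methoxy-16-oxohexadecanoate) 9 (not isolated)
Conditions: Ba(OH)2·8H2O (0.5 equiv), MeOH, rt; then 2 M HCl, Et2O
Reagents that add atoms: barium hydroxide, [Ba+2].[OH-].[OH-]
Why: Half saponification of a symmetric diester: the barium carboxylate 9 of the half ester is insoluble in methanol and precipitates, which protects the second ester group from hydroxide.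

Step 6
Reactants: 6 2,5-dihydroxy-3-methyl-1,4-benzoquinone; 10 16-methoxy-16-oxohexadecanoic acid (2 equiv)
Product: 11 methyl 15-(2,5-dihydroxy-4-methyl-3,6-dioxocyclohexa-1,4-dien-1-yl)pentadecanoate
Conditions: AgNO3 (0.3 equiv), (NH4)2S2O8 (2 equiv), MeCN/H2O (1:1), 65 °C
Reagents that add atoms: none
Why: Silver-catalysed peroxydisulfate decarboxylation, a Minisci-type radical alkylation of a quinone: divalent silver oxidises the carboxylate of 10, the primary radical adds to the only ring C–H of 6 and the adduct is reoxidised to the quinone, while the ester terminus is inert and the fully substituted product cannot be alkylated again.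

Step 7
Reactants: 11 methyl 15-(2,5-dihydroxy-4-methyl-3,6-dioxocyclohexa-1,4-dien-1-yl)pentadecanoate
Product: 13 15-(2,5-dihydroxy-4-methyl-3,6-dioxocyclohexa-1,4-dien-1-yl)pentadecanoic acid, via trilithium 15-(4-methyl-2,5-dioxido-3,6-dioxocyclohexa-1,4-dien-1-yl)pentadecanoate 12 (not isolated)
Conditions: LiOH (5 equiv), THF/H2O, argon, rt; then 1 M HCl
Reagents that add atoms: lithium hydroxide, [Li+].[OH-]
Why: Saponification of the methyl ester by hydroxide (acyl substitution); ring B merely ionises to its base-stable bis-enolate, the species through which 6 itself was made, and is reprotonated together with the carboxylate.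

Step 8
Reactants: 14 2,4-dimethoxy-3-methylbenzaldehyde
Product: 16 4,6-dimethoxy-5-methylbenzene-1,3-dicarbaldehyde, via 5-[chloro(methoxy)methyl]-2,4-dimethoxy-3-methylbenzaldehyde 15 (not isolated)
Conditions: Cl2CHOCH3 (2 equiv), TiCl4 (3 equiv), CH2Cl2, 0 °C to rt; then ice water
Reagents that add atoms: dichloromethyl methyl ether, COC(Cl)Cl; water, O
Why: Rieche formylation (Friedel–Crafts-type electrophilic substitution): C5 is ortho to one methoxy group, para to the other and meta to the formyl group, so every substituent directs the electrophile to the same carbon, and aqueous work-up hydrolyses the α-chloro ether 15 to the aldehyde.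

Step 9
Reactants: 16 4,6-dimethoxy-5-methylbenzene-1,3-dicarbaldehyde
Product: 18 4,6-dimethoxy-5-methylbenzene-1,3-diol, via 4,6-dimethoxy-5-methyl-1,3-phenylene diformate 17 (not isolated)
Conditions: mCPBA (2.5 equiv), CH2Cl2, rt; then MeOH, HCl (cat.), argon, rt
Reagents that add atoms: 3-chloroperoxybenzoic acid, OOC(=O)c1cccc(Cl)c1
Why: Twofold Baeyer–Villiger (Dakin-type) oxidation: each formyl group has an ortho and a para methoxy group, so the electron-rich aryl carbon migrates to oxygen, and the bis-formate 17 is cleaved by acidic methanolysis so that the air-sensitive diol never meets base.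

Step 10
Reactants: 18 4,6-dimethoxy-5-methylbenzene-1,3-diol
Product: 19 2-hydroxy-5-methoxy-6-methyl-1,4-benzoquinone
Conditions: (NH4)2Ce(NO3)6 (2.0 equiv, slow addition), MeCN/H2O, 0 °C
Reagents that add atoms: water, O
Why: Oxidative demethylation of a para-methoxyphenol to a quinone: 18 has a mirror plane through C5–CH3 and C2–H, so oxidation across either HO/OCH3 para pair gives the same compound, in which the surviving methoxy group necessarily sits beside the methyl group and the surviving hydroxyl beside the ring C–H, and slow addition keeps the cerium salt from attacking the product.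

Step 11
Reactants: 19 2-hydroxy-5-methoxy-6-methyl-1,4-benzoquinone (3 equiv); 13 15-(2,5-dihydroxy-4-methyl-3,6-dioxocyclohexa-1,4-dien-1-yl)pentadecanoic acid
Product: 20 3-[14-(2,5-dihydroxy-4-methyl-3,6-dioxocyclohexa-1,4-dien-1-yl)tetradecyl]-2-hydroxy-5-methoxy-6-methylcyclohexa-2,5-diene-1,4-dione (CNP0130251.0)
Conditions: AgNO3 (0.3 equiv), (NH4)2S2O8 (1.5 equiv), MeCN/H2O (1:1), 60 °C, short reaction time
Reagents that add atoms: none
Why: Peroxydisulfate oxidises monovalent to divalent silver, which oxidises the carboxylate of 13; loss of CO2 leaves a nucleophilic primary alkyl radical that adds to C3 of 19 (α to C4=O, β to the C2 hydroxyl), and the stabilised adduct radical is oxidised and deprotonated back to the quinone. The closest known reaction type is the silver/peroxydisulfate decarboxylative alkylation of quinones and 2-hydroxy-1,4-quinones by carboxylic acids, a Minisci-type homolytic substitution. No ring is closed and no stereocentre is created. Site selectivity is secured because 19 has a single ring C–H, while ring B of 13 and both rings of 20 are fully substituted, so neither self-trapping nor over-alkylation has an open position. Cross selectivity, ring A on one chain end and ring B on the other, was fixed earlier by the half ester 10, and 19 is used in excess so that the valuable acid is the limiting partner. The free hydroxyl groups and the methoxy group need no protection, and the short time at moderate temperature limits acid hydrolysis of the methyl-flanked methoxy group.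

Compound list
1 | 1,2,4,5-tetramethoxybenzene | COc1cc(OC)c(OC)cc1OC | starting material
2 | 2,3,5,6-tetramethoxyphenyllithium | [Li]c1c(OC)c(OC)cc(OC)c1OC | intermediate
3 | 2,3,5,6-tetramethoxytoluene | Cc1c(OC)c(OC)cc(OC)c1OC | intermediate
4 | 2,5-dimethoxy-3-methyl-1,4-benzoquinone | COC1=CC(=O)C(OC)=C(C)C1=O | intermediate
5 | disodium 2-methyl-3,6-dioxocyclohexa-1,4-diene-1,4-diolate | CC1=C([O-])C(=O)C=C([O-])C1=O.[Na+].[Na+] | intermediate
6 | 2,5-dihydroxy-3-methyl-1,4-benzoquinone | CC1=C(O)C(=O)C=C(O)C1=O | intermediate
7 | hexadecanedioic acid | OC(=O)CCCCCCCCCCCCCCC(O)=O | starting material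
8 | dimethyl hexadecanedioate | COC(=O)CCCCCCCCCCCCCCC(=O)OC | intermediate
9 | barium bis(16-methoxy-16-oxohexadecanoate) | COC(=O)CCCCCCCCCCCCCCC(=O)[O-].COC(=O)CCCCCCCCCCCCCCC(=O)[O-].[Ba+2] | intermediate
10 | 16-methoxy-16-oxohexadecanoic acid (hexadecanedioic acid monomethyl ester) | COC(=O)CCCCCCCCCCCCCCC(O)=O | intermediate
11 | methyl 15-(2,5-dihydroxy-4-methyl-3,6-dioxocyclohexa-1,4-dien-1-yl)pentadecanoate | COC(=O)CCCCCCCCCCCCCCC1=C(O)C(=O)C(C)=C(O)C1=O | intermediate
12 | trilithium 15-(4-methyl-2,5-dioxido-3,6-dioxocyclohexa-1,4-dien-1-yl)pentadecanoate | [Li+].[Li+].[Li+].[O-]C(=O)CCCCCCCCCCCCCCC1=C([O-])C(=O)C(C)=C([O-])C1=O | intermediate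
13 | 15-(2,5-dihydroxy-4-methyl-3,6-dioxocyclohexa-1,4-dien-1-yl)pentadecanoic acid | OC(=O)CCCCCCCCCCCCCCC1=C(O)C(=O)C(C)=C(O)C1=O | intermediate
14 | 2,4-dimethoxy-3-methylbenzaldehyde | COc1ccc(C=O)c(OC)c1C | starting material
15 | 5-[chloro(methoxy)methyl]-2,4-dimethoxy-3-methylbenzaldehyde (racemic, as its TiCl4 complex) | COC(Cl)c1cc(C=O)c(OC)c(C)c1OC | intermediate
16 | 4,6-dimethoxy-5-methylbenzene-1,3-dicarbaldehyde | O=Cc1cc(C=O)c(OC)c(C)c1OC | intermediate
17 | 4,6-dimethoxy-5-methyl-1,3-phenylene diformate | O=COc1cc(OC=O)c(OC)c(C)c1OC | intermediate
18 | 4,6-dimethoxy-5-methylbenzene-1,3-diol | Oc1cc(O)c(OC)c(C)c1OC | intermediate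
19 | 2-hydroxy-5-methoxy-6-methyl-1,4-benzoquinone | COC1=C(C)C(=O)C(O)=CC1=O | intermediate
20 | 3-[14-(2,5-dihydroxy-4-methyl-3,6-dioxocyclohexa-1,4-dien-1-yl)tetradecyl]-2-hydroxy-5-methoxy-6-methylcyclohexa-2,5-diene-1,4-dione (no stereocentre) | COC1=C(C)C(=O)C(O)=C(CCCCCCCCCCCCCCC2=C(O)C(=O)C(C)=C(O)C2=O)C1=O | target

Total step count: 11. Longest linear sequence: 6 steps (steps 1, 2, 3, 6, 7, 11).

Steps most likely to fail

Step 11. Decarboxylation of the precious acid may be outrun by oxidative degradation of the hydroxyquinone partners by sulfate radical anion, and the silver may be withdrawn as an insoluble hydroxyquinonate, so that little alkyl radical reaches the acceptor. The fallback releases the same radical without silver or peroxydisulfate. It sets out from 13, which is condensed with N-hydroxypyridine-2-thione (DCC, CH2Cl2, dark) to give the thiohydroxamate ester 2-thioxopyridin-1(2H)-yl 15-(2,5-dihydroxy-4-methyl-3,6-dioxocyclohexa-1,4-dien-1-yl)pentadecanoate F1. Visible-light irradiation of this ester with excess 19 in CH2Cl2 (Barton decarboxylation with a quinone as radical trap) should deliver the primary radical to C3 of 19. The adduct radical is oxidised by a second molecule of 19, whose hydroquinone is reoxidised by air on work-up, and the pyridylthiyl radical ends as the disulfide. The route is rejoined at 20.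

Step 6. The primary radical may be lost to over-oxidation or hydrogen abstraction before it meets the sparingly soluble dihydroxyquinone, or 6 may precipitate as its silver salt. The fallback is the thermal diacyl peroxide alkylation that is the classical way to alkylate 2,5-dihydroxy-1,4-benzoquinones. It sets out from 10, which with DCC and H2O2 in Et2O at 0 °C should give bis(16-methoxy-16-oxohexadecanoyl) peroxide F2. Heating this peroxide with 6 in acetic acid at 90–95 °C should transfer one ω-methoxycarbonylalkyl radical to the ring C–H with loss of CO2, the other acyloxy half returning as 10. The route is rejoined at 11.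

Step 10. The cerium salt, once in local excess, may oxidise the product at its free ring C–H (2-hydroxyquinones are themselves oxidisable there), and the acidic medium may strip the methyl-flanked methoxy group. The fallback replaces oxidation by hydrolysis. It sets out from 4, which with one equivalent of NaOH in THF/H2O at 0 °C should lose one vinylogous-ester methoxy group to give sodium 4-methoxy-5-methyl-3,6-dioxocyclohexa-1,4-dien-1-olate F3. The anionic ring resists a second attack, and acidification gives 19, where the route is rejoined. Attack beside the ring C–H is expected to be favoured in base because the enolate formed there lacks the α-methyl group, but the site would have to be proven by an NOE between OCH3 and ring CH3 and the isomer removed.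

Further compounds
F1 | step 11 | 2-thioxopyridin-1(2H)-yl 15-(2,5-dihydroxy-4-methyl-3,6-dioxocyclohexa-1,4-dien-1-yl)pentadecanoate | S=C1C=CC=CN1OC(=O)CCCCCCCCCCCCCCC2=C(O)C(=O)C(C)=C(O)C2=O
F2 | step 6 | bis(16-methoxy-16-oxohexadecanoyl) peroxide | COC(=O)CCCCCCCCCCCCCCC(=O)OOC(=O)CCCCCCCCCCCCCCC(=O)OC
F3 | step 10 | sodium 4-methoxy-5-methyl-3,6-dioxocyclohexa-1,4-dien-1-olate | COC1=C(C)C(=O)C([O-])=CC1=O.[Na+]
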